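**Plan**
Ring A is numbered as the acetophenone (C1 acetyl, C2 and C4 hydroxyl, O3 acylated, C6 pentyl); ring B as the benzoate (C1' carboxyl, C2' propyl, C4' OH, C6' OMe).
Ring B is a 6-alkyl-β-resorcylate, the aldol-folded form of a 3,5,7-trioxodecanoyl chain, and its carboxyl carbon sits on O3, the oxygen of ring A flanked by O2 and O4; this is what allows ester and ring to be made together.
The retrosynthesis removes the O-methyl and O-benzyl groups, then cuts the O3–C(=O) ester bond and the C1'–C2' ring bond in one operation. This leads back to a diketo-dioxinone (two enolate acylations from the trimethyldioxinone) and a ring A phenol (acetyl C–C bond and C3–O bond cut back to olivetol).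
Forward: the chain is assembled on the dioxinone (steps 1–2); ring A, present from the start, is benzylated, hydroxylated between the two ethers and acetylated (steps 3–5); ring B is built on O3 (step 6); 4'-O-benzylation, 6'-O-methylation and one hydrogenolysis finish the route (steps 7–9).
The target has no stereocentre and no stereogenic double bond, so no stereocontrol is needed.

Key step: step 6

Remark: metalated forms of a numbered compound (the lithium enolates of steps 1 and 2, the aryllithium of step 4) are treated as its reacting form and carry no number of their own.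

**Route**

Step 1
Reactants: 1 2,2,6-trimethyl-4H-1,3-dioxin-4-one; 2 acetyl chloride
Product: 3 2,2-dimethyl-6-(2-oxopropyl)-4H-1,3-dioxin-4-one
Conditions: LiN(SiMe3)2 (2 equiv), 1 (2 equiv), THF, −78 °C; then 2 (1 equiv), −78 → −20 °C; aq. NH4Cl
Reagents that add atoms: none
Why: γ-selective C-acylation (Claisen-type) of the vinylogous lithium enolate of 1 by the acid chloride should give the β-keto-dioxinone, the twofold amount of enolate absorbing the proton of the more acidic product.

Step 2
Reactants: 3 2,2-dimethyl-6-(2-oxopropyl)-4H-1,3-dioxin-4-one; 4 N-methoxy-N-methylbutanamide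
Product: 5 6-(2,4-dioxoheptyl)-2,2-dimethyl-4H-1,3-dioxin-4-one
Conditions: LiN(iPr)2 (2.2 equiv), THF, −78 °C; then 4, −78 → −30 °C; 1 M HCl quench; used without long storage
Reagents that add atoms: none
Why: crossed Claisen condensation of the dianion of 3, which reacts at its last-formed terminal carbon, with a Weinreb amide whose chelated tetrahedral adduct survives until the acidic quench, so that over-addition and proton quench by the product should not interfere.

Step 3
Reactants: 6 olivetol (5-pentylbenzene-1,3-diol)
Product: 7 1,3-bis(benzyloxy)-5-pentylbenzene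
Conditions: BnBr (2.2 equiv), K2CO3, DMF, rt
Reagents that add atoms: benzyl bromide BrCc1ccccc1
Why: twofold Williamson etherification of the two equivalent phenols.

Step 4
Reactants: 7 1,3-bis(benzyloxy)-5-pentylbenzene
Product: 9 2,6-bis(benzyloxy)-4-pentylphenol, via dimethyl [2,6-bis(benzyloxy)-4-pentylphenyl]boronate 8 (not isolated)
Conditions: n-BuLi (1.2 equiv), THF, 0 °C; B(OMe)3, −78 °C → rt; then 30% H2O2, aq. NaOH, 0 °C → rt
Reagents that add atoms: trimethyl borate COB(OC)OC (boron and methoxy groups of 8); hydrogen peroxide OO (oxygen of 9)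
Why: directed ortho-metalation at the ring position flanked by both ether oxygens (the most acidic aryl C–H, lithiated briefly at 0 °C so that benzylic deprotonation stays minor), boration of the aryllithium and oxidative boron-to-oxygen aryl shift should deliver the phenol between the two benzyl ethers.

Step 5
Reactants: 9 2,6-bis(benzyloxy)-4-pentylphenol
Product: 11 1-[2,4-bis(benzyloxy)-3-hydroxy-6-pentylphenyl]ethan-1-one, via 3-acetyl-2,6-bis(benzyloxy)-4-pentylphenyl acetate 10 (not isolated)
Conditions: AcOH, (CF3CO)2O, CH2Cl2, 0 °C → rt; concentrate; then K2CO3, MeOH, rt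
Reagents that add atoms: acetic acid CC(=O)O
Why: Friedel–Crafts acylation by acetyl trifluoroacetate made in the flask should enter at C3 of the phenol (identical with C5 by symmetry, ortho and para to the benzyloxy groups, the only free ring positions) without a metal Lewis acid that could strip the benzyl ether next to the new ketone; the phenol is O-acetylated along the way and the aryl acetate is then cleaved by base-catalysed methanolysis.

Step 6
Reactants: 5 6-(2,4-dioxoheptyl)-2,2-dimethyl-4H-1,3-dioxin-4-one; 11 1-[2,4-bis(benzyloxy)-3-hydroxy-6-pentylphenyl]ethan-1-one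
Product: 15 3-acetyl-2,6-bis(benzyloxy)-4-pentylphenyl 2,4-dihydroxy-6-propylbenzoate, via acylketene 3,5,7-trioxodec-1-en-1-one 12 (not isolated), via aryl 3,5,7-trioxodecanoate 13 (not isolated), via cyclic aldol adduct 14 (not isolated)
Conditions: 5 (1.3 equiv), PhMe (0.5 M in 11), 110 °C; cool, then Et3N, CH2Cl2, 0 °C → rt; then HCl (4 M in dioxane), rt
Reagents that add atoms: none
Why: Heating 5 should cause a retro-hetero-Diels–Alder loss of acetone to acylketene 12, and the single free hydroxyl of 11 (O3) adds to the ketene carbon through a six-membered hydrogen-bonded transition state, forming the ester C–O bond of 13. Et3N then enolises the carbon between the aryl ester and the first ketone (future C1'), which attacks the butanoyl ketone (future C2') in a 6-(enolexo)-exo-trig aldol addition to 14; acid-promoted loss of water and enolisation of the two remaining ketones close benzene ring B. The closest known reaction type is dioxinone thermolysis with O–H capture of the acylketene (phenols are established traps) followed by biomimetic aldol aromatisation of a 3,5,7-triketo ester to a β-resorcylate. No stereocentre is formed. Two selectivities are needed: capture by the phenol must outrun attack of the chain enol on the ketene (pyranone formation), which is favoured by a concentrated solution with all of 11 present from the start and O3 as its only hydroxyl; and the carbon aldol must outrun lactonisation or Claisen closure with loss of the ring A phenoxide, which a weak amine base in an aprotic solvent at 0 °C should favour because the C1'–H of an aryl β-keto ester is readily enolised and no alkoxide is present. The ring A methyl ketone is far less acidic than the triketo chain, and the benzyl ethers should tolerate heat, amine and brief HCl.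

Step 7
Reactants: 15 3-acetyl-2,6-bis(benzyloxy)-4-pentylphenyl 2,4-dihydroxy-6-propylbenzoate
Product: 16 3-acetyl-2,6-bis(benzyloxy)-4-pentylphenyl 4-(benzyloxy)-2-hydroxy-6-propylbenzoate
Conditions: BnBr (1.05 equiv), K2CO3 (1.1 equiv), acetone, rt
Reagents that add atoms: benzyl bromide BrCc1ccccc1
Why: Williamson etherification selective for the C4' hydroxyl, which is the more acidic one (para to the ester) and is not held in the hydrogen bond that ties the C6' hydroxyl to the ester carbonyl; this benzyl ether leaves in the final hydrogenolysis with the other two.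

Step 8
Reactants: 16 3-acetyl-2,6-bis(benzyloxy)-4-pentylphenyl 4-(benzyloxy)-2-hydroxy-6-propylbenzoate
Product: 17 3-acetyl-2,6-bis(benzyloxy)-4-pentylphenyl 4-(benzyloxy)-2-methoxy-6-propylbenzoate
Conditions: MeI, K2CO3, DMF, rt → 40 °C
Reagents that add atoms: iodomethane CI
Why: Williamson methylation of the remaining chelated phenol under slightly more forcing conditions; the ester is shielded by two ortho substituents on each ring and carbonate is not nucleophilic enough to cleave it.

Step 9
Reactants: 17 3-acetyl-2,6-bis(benzyloxy)-4-pentylphenyl 4-(benzyloxy)-2-methoxy-6-propylbenzoate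
Product: 18 3-acetyl-2,6-dihydroxy-4-pentylphenyl 4-hydroxy-2-methoxy-6-propylbenzoate (target)
Conditions: H2 (1 atm), 10% Pd/C, EtOAc, rt
Reagents that add atoms: none
Why: catalytic hydrogenolysis of the three benzyl aryl ethers under neutral conditions should leave the ester, the methyl ether and the hindered, hydrogen-bonded aryl ketone untouched and supplies no base that could move the aroyl group to the neighbouring free hydroxyls.

**Compound list**
1 | 2,2,6-trimethyl-4H-1,3-dioxin-4-one | CC1=CC(=O)OC(C)(C)O1 | starting material
2 | acetyl chloride | CC(=O)Cl | starting material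
3 | 2,2-dimethyl-6-(2-oxopropyl)-4H-1,3-dioxin-4-one | CC(=O)CC1=CC(=O)OC(C)(C)O1 | intermediate
4 | N-methoxy-N-methylbutanamide | CCCC(=O)N(C)OC | starting material
5 | 6-(2,4-dioxoheptyl)-2,2-dimethyl-4H-1,3-dioxin-4-one | CCCC(=O)CC(=O)CC1=CC(=O)OC(C)(C)O1 | intermediate
6 | olivetol (5-pentylbenzene-1,3-diol) | CCCCCc1cc(O)cc(O)c1 | starting material
7 | 1,3-bis(benzyloxy)-5-pentylbenzene | CCCCCc1cc(OCc2ccccc2)cc(OCc2ccccc2)c1 | intermediate
8 | dimethyl [2,6-bis(benzyloxy)-4-pentylphenyl]boronate | CCCCCc1cc(OCc2ccccc2)c(B(OC)OC)c(OCc2ccccc2)c1 | intermediate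
9 | 2,6-bis(benzyloxy)-4-pentylphenol | CCCCCc1cc(OCc2ccccc2)c(O)c(OCc2ccccc2)c1 | intermediate
10 | 3-acetyl-2,6-bis(benzyloxy)-4-pentylphenyl acetate | CCCCCc1cc(OCc2ccccc2)c(OC(C)=O)c(OCc2ccccc2)c1C(C)=O | intermediate
11 | 1-[2,4-bis(benzyloxy)-3-hydroxy-6-pentylphenyl]ethan-1-one | CCCCCc1cc(OCc2ccccc2)c(O)c(OCc2ccccc2)c1C(C)=O | intermediate
12 | 3,5,7-trioxodec-1-en-1-one (acylketene) | CCCC(=O)CC(=O)CC(=O)C=C=O | intermediate
13 | 3-acetyl-2,6-bis(benzyloxy)-4-pentylphenyl 3,5,7-trioxodecanoate | CCCC(=O)CC(=O)CC(=O)CC(=O)Oc1c(OCc2ccccc2)cc(CCCCC)c(C(C)=O)c1OCc1ccccc1 | intermediate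
14 | 3-acetyl-2,6-bis(benzyloxy)-4-pentylphenyl 2-hydroxy-4,6-dioxo-2-propylcyclohexane-1-carboxylate | CCCC1(O)CC(=O)CC(=O)C1C(=O)Oc1c(OCc2ccccc2)cc(CCCCC)c(C(C)=O)c1OCc1ccccc1 | intermediate
15 | 3-acetyl-2,6-bis(benzyloxy)-4-pentylphenyl 2,4-dihydroxy-6-propylbenzoate | CCCCCc1cc(OCc2ccccc2)c(OC(=O)c2c(CCC)cc(O)cc2O)c(OCc2ccccc2)c1C(C)=O | intermediate
16 | 3-acetyl-2,6-bis(benzyloxy)-4-pentylphenyl 4-(benzyloxy)-2-hydroxy-6-propylbenzoate | CCCCCc1cc(OCc2ccccc2)c(OC(=O)c2c(CCC)cc(OCc3ccccc3)cc2O)c(OCc2ccccc2)c1C(C)=O | intermediate
17 | 3-acetyl-2,6-bis(benzyloxy)-4-pentylphenyl 4-(benzyloxy)-2-methoxy-6-propylbenzoate | CCCCCc1cc(OCc2ccccc2)c(OC(=O)c2c(CCC)cc(OCc3ccccc3)cc2OC)c(OCc2ccccc2)c1C(C)=O | intermediate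
18 | 3-acetyl-2,6-dihydroxy-4-pentylphenyl 4-hydroxy-2-methoxy-6-propylbenzoate (CNP0112527.0) | CCCCCc1cc(O)c(OC(=O)c2c(CCC)cc(O)cc2OC)c(O)c1C(C)=O | target

**Count**
Total steps: 9. Longest linear sequence: 7 steps (olivetol 6 to target 18, steps 3–9); the dioxinone branch (steps 1–2) joins at step 6.

**Steps most likely to fail**

Step 6. The acylketene may be consumed by attack of its own chain enol (pyranone formation) before the hindered phenol adds. After capture, the triketo aryl ester may close through oxygen or by Claisen-type acylation with expulsion of the ring A phenoxide instead of through the aldol. The fallback aromatises ring B first and makes the ester afterwards. It sets out from 5: Et3N in CH2Cl2 followed by acidification should close the aldol onto the dioxinone carbon and give 7-hydroxy-2,2-dimethyl-5-propyl-4H-1,3-benzodioxin-4-one F1. BnBr and K2CO3 in acetone give 7-(benzyloxy)-2,2-dimethyl-5-propyl-4H-1,3-benzodioxin-4-one F2. KOH in aqueous DMSO followed by cold dilute HCl opens the acetonide to 4-(benzyloxy)-2-hydroxy-6-propylbenzoic acid F3. (CF3CO)2O in toluene at rt converts F3 into 4-(benzyloxy)-2-hydroxy-6-propylbenzoic trifluoroacetic anhydride F4, which should acylate phenol 11 in the same flask (the classical depside esterification). The product is 16, where the route is rejoined before step 8.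

Step 4. Deprotonation at a benzylic OCH2 group followed by a [1,2]-Wittig shift may compete with ring lithiation. The fallback does the metalation on acetal-protected oxygens and changes the protecting groups afterwards. It sets out from 6: MOMCl and iPr2NEt in CH2Cl2 give 1,3-bis(methoxymethoxy)-5-pentylbenzene F5. n-BuLi in THF at 0 °C, then B(OMe)3, give dimethyl [2,6-bis(methoxymethoxy)-4-pentylphenyl]boronate F6, which H2O2 and aq. NaOH oxidise in the same flask to 2,6-bis(methoxymethoxy)-4-pentylphenol F7. Allyl bromide and K2CO3 in DMF give 1,3-bis(methoxymethoxy)-5-pentyl-2-(prop-2-en-1-yloxy)benzene F8. HCl in MeOH at 40 °C removes the two acetals to give 5-pentyl-2-(prop-2-en-1-yloxy)benzene-1,3-diol F9. BnBr and K2CO3 in DMF give 1,3-bis(benzyloxy)-5-pentyl-2-(prop-2-en-1-yloxy)benzene F10. Pd(PPh3)4 with morpholine in THF removes the allyl group and returns to the route at 9.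

Step 5. A benzyl group may be lost or migrate under the acidic acylation conditions (most readily the one ortho to the new ketone), or the reaction may stop at the O-acetate. The fallback introduces the acetyl group through an aryl anion instead of an acylium ion. It sets out from 9: N-bromosuccinimide in MeCN at 0 °C should brominate the only free activated ring position and give 2,6-bis(benzyloxy)-3-bromo-4-pentylphenol F11. n-BuLi (2.2 equiv) in THF at −78 °C forms the phenoxide and then exchanges bromine for lithium, and N-methoxy-N-methylacetamide acylates the aryllithium (Weinreb ketone synthesis). This returns to the route at 11.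

**Further compounds**
F1 | step 6 | 7-hydroxy-2,2-dimethyl-5-propyl-4H-1,3-benzodioxin-4-one | CCCc1cc(O)cc2OC(C)(C)OC(=O)c12
F2 | step 6 | 7-(benzyloxy)-2,2-dimethyl-5-propyl-4H-1,3-benzodioxin-4-one | CCCc1cc(OCc3ccccc3)cc2OC(C)(C)OC(=O)c12
F3 | step 6 | 4-(benzyloxy)-2-hydroxy-6-propylbenzoic acid | CCCc1cc(OCc2ccccc2)cc(O)c1C(=O)O
F4 | step 6 | 4-(benzyloxy)-2-hydroxy-6-propylbenzoic trifluoroacetic anhydride | CCCc1cc(OCc2ccccc2)cc(O)c1C(=O)OC(=O)C(F)(F)F
F5 | step 4 | 1,3-bis(methoxymethoxy)-5-pentylbenzene | CCCCCc1cc(OCOC)cc(OCOC)c1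
F6 | step 4 | dimethyl [2,6-bis(methoxymethoxy)-4-pentylphenyl]boronate | CCCCCc1cc(OCOC)c(B(OC)OC)c(OCOC)c1
F7 | step 4 | 2,6-bis(methoxymethoxy)-4-pentylphenol | CCCCCc1cc(OCOC)c(O)c(OCOC)c1
F8 | step 4 | 1,3-bis(methoxymethoxy)-5-pentyl-2-(prop-2-en-1-yloxy)benzene | CCCCCc1cc(OCOC)c(OCC=C)c(OCOC)c1
F9 | step 4 | 5-pentyl-2-(prop-2-en-1-yloxy)benzene-1,3-diol | CCCCCc1cc(O)c(OCC=C)c(O)c1
F10 | step 4 | 1,3-bis(benzyloxy)-5-pentyl-2-(prop-2-en-1-yloxy)benzene | CCCCCc1cc(OCc2ccccc2)c(OCC=C)c(OCc2ccccc2)c1
F11 | step 5 | 2,6-bis(benzyloxy)-3-bromo-4-pentylphenol | CCCCCc1cc(OCc2ccccc2)c(O)c(OCc2ccccc2)c1Br
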